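Myrtucommulone K is the inverse-demand hetero-Diels–Alder adduct of isobutylidene-syncarpic acid and the strained E-olefin C4=C5 of (−)-β-caryophyllene, so the route rests on that olefin inside the nine-membered ring C1–C9. The ring is built one carbon short: C4 is first the apex of a dibromocyclopropane fused to an eight-membered ring. Silver-assisted disrotatory opening inserts C4 and gives a nine-membered ring-trans 2-bromoallyl cation. Because C8, the future methylene carbon, lies 1,5 to C3 across the ring, a transannular hydride shift from the C8 silyl ether quenches the cation, fixing the olefin position and unveiling the C8 ketone in the same operation. The precursor is a 9,9-dibromobicyclo[6.1.0]nonane silyl ether carrying the C1 side chain.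

Key step: step 7

Remark: atoms carry caryophyllane labels throughout (C1 and C9 the cyclobutane CH carbons, C10 its CH2, C11 its CMe2, C4 the methyl-bearing and C8 the methylene-bearing ring carbon). Assumption: the oxazaborolidinium catalyst shows on the eight-membered dienone the facial preference it has on simple 2-cycloalkenones, and its enantiomer is chosen to give (R) at C1.

Step 1
Reactants: 1 (1Z,5Z)-cycloocta-1,5-diene (excess)
Product: 4 (2Z,5Z)-cycloocta-2,5-dien-1-one, via allylic hydroperoxide 2 (not isolated), via allylic peracetate 3 (not isolated)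
Conditions: O2, tetraphenylporphyrin (cat.), hν (visible), CH2Cl2, 0 °C, to partial conversion; then Ac2O, pyridine, DMAP (cat.), 0 °C to rt
Reagents that add atoms: dioxygen O=O
Why: The Schenck ene reaction of singlet oxygen with one cis-olefin puts oxygen on one olefinic carbon and shifts the double bond to give the skipped dienyl hydroperoxide, and Kornblum–DeLaMare dehydration of its peracetate should give the enone, whose electron-poor olefin is inert to singlet oxygen.

Step 2
Reactants: 4 (2Z,5Z)-cycloocta-2,5-dien-1-one; 5 1-methoxy-2-methyl-1-(trimethylsilyloxy)prop-1-ene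
Product: 7 methyl 2-methyl-2-[(1R,3Z)-7-oxocyclooct-3-en-1-yl]propanoate, via silyl enol ether 6 (not isolated)
Conditions: chiral oxazaborolidinium triflimide (20 mol %; from the B-(o-tolyl) oxazaborolidine of α,α-diphenylprolinol and HN(SO2CF3)2), Ph3PO (25 mol %), toluene, −20 °C; then 1 M HCl, THF
Reagents that add atoms: none
Why: In this catalytic enantioselective Mukaiyama–Michael addition the cationic boron Lewis acid binds the enone carbonyl and shields one face, so the ketene acetal should add to C1 from the open face and set C1 as (R), the isolated C3=C5 olefin staying untouched.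

Step 3
Reactants: 7 methyl 2-methyl-2-[(1R,3Z)-7-oxocyclooct-3-en-1-yl]propanoate
Product: 8 (4Z,7R)-7-(1-hydroxy-2-methylpropan-2-yl)cyclooct-4-en-1-ol (both carbinol epimers)
Conditions: LiAlH4, THF, 0 °C to reflux; aqueous NaOH work-up
Reagents that add atoms: none
Why: Hydride reduction of the ketone and the hindered ester should give the diol; the C8 carbinol forms as an epimer mixture, which does not matter because C8 becomes a carbonyl again in step 7.

Step 4
Reactants: 8 (4Z,7R)-7-(1-hydroxy-2-methylpropan-2-yl)cyclooct-4-en-1-ol
Product: 9 2-[(1R,3Z)-7-hydroxycyclooct-3-en-1-yl]-2-methylpropyl 4-methylbenzenesulfonate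
Conditions: TsCl (1.05 equiv), pyridine, CH2Cl2, 0 °C
Reagents that add atoms: 4-toluenesulfonyl chloride Cc1ccc(cc1)S(Cl)(=O)=O
Why: Selective tosylation of the primary over the secondary ring hydroxyl is expected, since attack of oxygen on sulfur is little slowed by the neopentyl position.

Step 5
Reactants: 9 2-[(1R,3Z)-7-hydroxycyclooct-3-en-1-yl]-2-methylpropyl 4-methylbenzenesulfonate
Product: 10 2-[(1R,3Z)-7-(tert-butyldimethylsilyloxy)cyclooct-3-en-1-yl]-2-methylpropyl 4-methylbenzenesulfonate
Conditions: TBSOSO2CF3, 2,6-lutidine, CH2Cl2, −78 °C to 0 °C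
Reagents that add atoms: tert-butyldimethylsilyl trifluoromethanesulfonate CC(C)(C)[Si](C)(C)OS(=O)(=O)C(F)(F)F
Why: Silylation of the secondary alcohol with a silyl triflate gives an ether that survives the carbene step and later makes the C8–H bond a good hydride donor.

Step 6
Reactants: 10 2-[(1R,3Z)-7-(tert-butyldimethylsilyloxy)cyclooct-3-en-1-yl]-2-methylpropyl 4-methylbenzenesulfonate
Product: 11 2-[(3R)-9,9-dibromo-5-(tert-butyldimethylsilyloxy)bicyclo[6.1.0]nonan-3-yl]-2-methylpropyl 4-methylbenzenesulfonate (cis-fused; cyclopropane anti to the side chain drawn)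
Conditions: CHBr3, KOtBu, pentane, −10 °C to rt
Reagents that add atoms: bromoform BrC(Br)Br
Why: Stereospecific dibromocarbene addition to the cis-olefin should give the cis-fused gem-dibromocyclopropane with C4 as its apex; the neopentyl tosylate and silyl ether resist the alkoxide, and the face of addition is immaterial because the cyclopropane stereocentres vanish in step 7.

Step 7
Reactants: 11 2-[(3R)-9,9-dibromo-5-(tert-butyldimethylsilyloxy)bicyclo[6.1.0]nonan-3-yl]-2-methylpropyl 4-methylbenzenesulfonate
Product: 14 2-[(1R,4Z)-4-bromo-8-oxocyclonon-4-en-1-yl]-2-methylpropyl 4-methylbenzenesulfonate (ring-trans olefin), via 2-bromoallyl cation 12 (not isolated), via silyloxycarbenium ion 13 (not isolated)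
Conditions: AgOSO2CF3 (1.5 equiv), 2,6-di-tert-butyl-4-methylpyridine (0.2 equiv), CH2Cl2, −20 °C to 20 °C, dark; then aqueous NaHCO3/NH3
Reagents that add atoms: none
Why: Proposed new method: silver-assisted loss of the exo bromide is concerted with disrotatory 2π-electrocyclic opening of the C3–C5 bond in which both ring bonds turn outward, so the eight-membered ring becomes a nine-membered ring holding a ring-trans 2-bromoallyl cation over C3–C4–C5 (closest known type: silver-promoted solvolytic ring expansion of 9,9-dibromobicyclo[6.1.0]nonanes to trans-2-bromocyclononenyl derivatives). Instead of an external nucleophile, the cation should be quenched by a transannular 1,5-hydride shift from the silyloxy-bearing C8–H to C3 through a six-membered transition state (closest known type: transannular hydride shifts from carbinol carbons to medium-ring cations, giving ketones). This leaves the C4=C5 bond ring-trans with bromine on C4 and turns C8 into a silyloxycarbenium ion, which triflate desilylates to the ketone. No ring is closed; the nine-membered ring arises by cleavage of the zero-atom bridge of the bicyclo[6.1.0]nonane, and no stereocentre is created, the olefin geometry being fixed by orbital symmetry and by departure of the exo bromide while C1 is untouched. The step needs the 1,5-shift to C3 to beat a 1,4-shift to C5, proton loss, ion-pair collapse and attack by the C8 oxygen. The six-membered geometry, the hydridic α-silyloxy C–H bond, the non-nucleophilic medium, the reversibility of triflate capture and the strain of the bridged trans-cycloalkenes that oxygen attack would form should secure this.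

Step 8
Reactants: 14 2-[(1R,4Z)-4-bromo-8-oxocyclonon-4-en-1-yl]-2-methylpropyl 4-methylbenzenesulfonate
Product: 15 2-methyl-2-[(1R,4E)-4-methyl-8-oxocyclonon-4-en-1-yl]propyl 4-methylbenzenesulfonate
Conditions: MeZnCl (commercial THF solution, 1.5 equiv), Pd[P(t-Bu)3]2 (5 mol %), THF, 20 °C
Reagents that add atoms: methylzinc chloride C[Zn]Cl
Why: In this Negishi coupling, oxidative addition of zerovalent palladium to the alkenyl bromide and reductive elimination go with retention, so the ring-trans bromoalkene should become the E-trisubstituted C4=C5 olefin, and the organozinc spares the ketone and the neopentyl tosylate.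

Step 9
Reactants: 15 2-methyl-2-[(1R,4E)-4-methyl-8-oxocyclonon-4-en-1-yl]propyl 4-methylbenzenesulfonate
Product: 16 (1R,4E,9S)-4,11,11-trimethylbicyclo[7.2.0]undec-4-en-8-one
Conditions: KOtBu, t-BuOH/THF, 25 °C
Reagents that add atoms: none
Why: Intramolecular enolate alkylation (4-exo-tet, helped by the gem-dimethyl group) should close C9–C10, whereas the C7 enolate would have to build a bridged six-membered ring across the medium ring; the epimerisable C9 settles under these equilibrating conditions in the more stable trans ring fusion relative to the fixed C1.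

Step 10
Reactants: 16 (1R,4E,9S)-4,11,11-trimethylbicyclo[7.2.0]undec-4-en-8-one
Product: 17 (−)-β-caryophyllene, (1R,4E,9S)-4,11,11-trimethyl-8-methylidenebicyclo[7.2.0]undec-4-ene
Conditions: Ph3PCH3Br, KOtBu, THF, 0 °C to 60 °C
Reagents that add atoms: methyltriphenylphosphonium bromide (as its ylide) C[P+](c1ccccc1)(c1ccccc1)c1ccccc1.[Br-]
Why: Wittig methylenation of the C8 ketone should install the exocyclic methylene, and the basic medium cannot scramble C9 because the trans fusion is the thermodynamic one.

Step 11
Reactants: 17 (−)-β-caryophyllene; 18 syncarpic acid; 19 isobutyraldehyde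
Product: 21 myrtucommulone K, via alkylidene trione 20 (not isolated)
Conditions: ethylenediammonium diacetate (cat.), 1,4-dioxane, 80 °C, sealed tube
Reagents that add atoms: none
Why: Knoevenagel condensation gives the electron-poor 1-oxadiene, which should add in an inverse-electron-demand hetero-Diels–Alder reaction to the strained endocyclic E-olefin rather than the methylene, with O bonding to the more substituted C4; suprafacial addition fixes the trans relation of the C4 methyl and H5, attack on the exposed outer face of the olefin relates both to C1/C9, the endo/exo orientation of the heterodiene sets the isopropyl-bearing carbon, and the target diastereomer is separated by chromatography.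

Compound list
1 | (1Z,5Z)-cycloocta-1,5-diene | C1/C=C\CC/C=C\C1 | starting material
2 | (2Z,5Z)-cycloocta-2,5-dien-1-yl hydroperoxide (racemic) | OOC1/C=C\C/C=C\CC1 | intermediate
3 | (2Z,5Z)-cycloocta-2,5-dien-1-yl peroxyacetate (racemic) | CC(=O)OOC1/C=C\C/C=C\CC1 | intermediate
4 | (2Z,5Z)-cycloocta-2,5-dien-1-one | O=C1/C=C\C/C=C\CC1 | intermediate
5 | 1-methoxy-2-methyl-1-(trimethylsilyloxy)prop-1-ene | COC(O[Si](C)(C)C)=C(C)C | starting material
6 | methyl 2-methyl-2-[(1R,3Z)-7-(trimethylsilyloxy)cycloocta-3,7-dien-1-yl]propanoate | C[Si](C)(C)OC1=C[C@H](C(C)(C)C(=O)OC)C/C=C\CC1 | intermediate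
7 | methyl 2-methyl-2-[(1R,3Z)-7-oxocyclooct-3-en-1-yl]propanoate | O=C1C[C@H](C(C)(C)C(=O)OC)C/C=C\CC1 | intermediate
8 | (4Z,7R)-7-(1-hydroxy-2-methylpropan-2-yl)cyclooct-4-en-1-ol, both C1 epimers | OC1C[C@H](C(C)(C)CO)C/C=C\CC1 | intermediate
9 | 2-[(1R,3Z)-7-hydroxycyclooct-3-en-1-yl]-2-methylpropyl 4-methylbenzenesulfonate, both carbinol epimers | OC1C[C@H](C(C)(C)COS(=O)(=O)c2ccc(C)cc2)C/C=C\CC1 | intermediate
10 | 2-[(1R,3Z)-7-(tert-butyldimethylsilyloxy)cyclooct-3-en-1-yl]-2-methylpropyl 4-methylbenzenesulfonate, both silyloxy epimers | CC(C)(C)[Si](C)(C)OC1C[C@H](C(C)(C)COS(=O)(=O)c2ccc(C)cc2)C/C=C\CC1 | intermediate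
11 | 2-[(3R)-9,9-dibromo-5-(tert-butyldimethylsilyloxy)bicyclo[6.1.0]nonan-3-yl]-2-methylpropyl 4-methylbenzenesulfonate, cis-fused, cyclopropane anti to the side chain, both silyloxy epimers | CC(C)(C)[Si](C)(C)OC1C[C@H](C(C)(C)COS(=O)(=O)c2ccc(C)cc2)C[C@@H]3[C@H](CC1)C3(Br)Br | intermediate
12 | ring-trans 2-bromoallyl cation over C3–C4–C5 of the nine-membered ring (one resonance form), triflate | CC(C)(C)[Si](C)(C)OC1C[C@H](C(C)(C)COS(=O)(=O)c2ccc(C)cc2)C/C=C(Br)/[CH+]CC1.[O-]S(=O)(=O)C(F)(F)F | intermediate
13 | O-silyl oxocarbenium ion at C8 of the ring-trans 4-bromocyclononene, triflate | CC(C)(C)[Si](C)(C)[O+]=C1C[C@H](C(C)(C)COS(=O)(=O)c2ccc(C)cc2)CC/C(Br)=C/CC1.[O-]S(=O)(=O)C(F)(F)F | intermediate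
14 | 2-[(1R,4Z)-4-bromo-8-oxocyclonon-4-en-1-yl]-2-methylpropyl 4-methylbenzenesulfonate (ring-trans olefin) | O=C1C[C@H](C(C)(C)COS(=O)(=O)c2ccc(C)cc2)CC/C(Br)=C/CC1 | intermediate
15 | 2-methyl-2-[(1R,4E)-4-methyl-8-oxocyclonon-4-en-1-yl]propyl 4-methylbenzenesulfonate | O=C1C[C@H](C(C)(C)COS(=O)(=O)c2ccc(C)cc2)CC/C(C)=C/CC1 | intermediate
16 | (1R,4E,9S)-4,11,11-trimethylbicyclo[7.2.0]undec-4-en-8-one | C/C/1=C\CCC(=O)[C@H]2CC([C@@H]2CC1)(C)C | intermediate
17 | (−)-β-caryophyllene, (1R,4E,9S)-4,11,11-trimethyl-8-methylidenebicyclo[7.2.0]undec-4-ene | C/C/1=C\CCC(=C)[C@H]2CC([C@@H]2CC1)(C)C | intermediate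
18 | syncarpic acid, 2,2,4,4-tetramethylcyclohexane-1,3,5-trione | CC1(C)C(=O)CC(=O)C(C)(C)C1=O | starting material
19 | isobutyraldehyde, 2-methylpropanal | CC(C)C=O | starting material
20 | 2,2,4,4-tetramethyl-6-(2-methylpropylidene)cyclohexane-1,3,5-trione | CC(C)C=C1C(=O)C(C)(C)C(=O)C(C)(C)C1=O | intermediate
21 | myrtucommulone K | C=C1CC[C@H]2[C@@H](C(C)C)C3=C(O[C@]2(C)CC[C@@H]2[C@@H]1CC2(C)C)C(C)(C)C(=O)C(C)(C)C3=O | target

Total step count: 11. Longest linear sequence: 11 steps (1 to 21).

Steps most likely to fail

Step 7 (bears the label Proposed new method): the allyl cation may lose a proton, collapse with the counter-ion, or take the hydride at C5 by a 1,4-shift before the 1,5-shift occurs. The fallback sets out from 11, comes back at 14 and uses known chemistry only. The silver-promoted ring expansion is run with AgOSO2CF3 in CH2Cl2 at −40 °C in the presence of excess triethylsilane, so that the cation is reduced intermolecularly (ionic hydrogenation) to the ring-trans bromoalkene silyl ether 2-[(1R,4Z)-4-bromo-8-(tert-butyldimethylsilyloxy)cyclonon-4-en-1-yl]-2-methylpropyl 4-methylbenzenesulfonate F1. The regioisomer from hydride attack at C5 is removed on AgNO3-impregnated silica. Bu4NF in THF then frees the alcohol 2-[(1R,4Z)-4-bromo-8-hydroxycyclonon-4-en-1-yl]-2-methylpropyl 4-methylbenzenesulfonate F2, and Dess–Martin periodinane oxidises it to 14.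

Step 8: the strained ring-trans bromoalkene may bind palladium, or isomerise to the cis olefin by palladium hydride addition and elimination, so that coupling stalls or the geometry is lost. The fallback sets out from 11 and comes back at 15. The methyl group is installed before the ring expansion: bromine–lithium exchange with n-BuLi in THF at −95 °C gives the α-bromocyclopropyllithium F3, which is allowed to equilibrate to the isomer with bromine exo and is then methylated with MeI with retention to the 9-exo-bromo-9-endo-methyl analogue of 11 F4. Under the conditions of step 7, F4 should open to the 2-methylallyl cation and give 15 directly after the hydride shift.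

Step 11: facial and endo/exo selectivity of the cycloaddition may be poor, and the heterodiene or traces of acid may attack the exocyclic methylene or trigger transannular cyclisation. The fallback sets out from 16 and comes back at 21. The three-component Knoevenagel/hetero-Diels–Alder reaction is run on 16 with 18 and 19 under the conditions of step 11; the strained E-olefin is its only olefin. This gives the 8-oxo analogue of myrtucommulone K (C8 ketone in place of the methylene) F5, whose least hindered ketone is then methylenated with Zn, CH2Br2 and TiCl4 (Takai–Lombardo) to give 21.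

Further compounds
F1 | step 7 | 2-[(1R,4Z)-4-bromo-8-(tert-butyldimethylsilyloxy)cyclonon-4-en-1-yl]-2-methylpropyl 4-methylbenzenesulfonate (ring-trans olefin) | CC(C)(C)[Si](C)(C)OC1C[C@H](C(C)(C)COS(=O)(=O)c2ccc(C)cc2)CC/C(Br)=C/CC1
F2 | step 7 | 2-[(1R,4Z)-4-bromo-8-hydroxycyclonon-4-en-1-yl]-2-methylpropyl 4-methylbenzenesulfonate (ring-trans olefin) | OC1C[C@H](C(C)(C)COS(=O)(=O)c2ccc(C)cc2)CC/C(Br)=C/CC1
F3 | step 8 | 2-[(3R)-9-exo-bromo-5-(tert-butyldimethylsilyloxy)-9-endo-lithiobicyclo[6.1.0]nonan-3-yl]-2-methylpropyl 4-methylbenzenesulfonate | CC(C)(C)[Si](C)(C)OC1C[C@H](C(C)(C)COS(=O)(=O)c2ccc(C)cc2)C[C@@H]3[C@H](CC1)[C@@]3([Li])Br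
F4 | step 8 | 2-[(3R)-9-exo-bromo-5-(tert-butyldimethylsilyloxy)-9-endo-methylbicyclo[6.1.0]nonan-3-yl]-2-methylpropyl 4-methylbenzenesulfonate | CC(C)(C)[Si](C)(C)OC1C[C@H](C(C)(C)COS(=O)(=O)c2ccc(C)cc2)C[C@@H]3[C@H](CC1)[C@@]3(C)Br
F5 | step 11 | 8-oxo analogue of myrtucommulone K (C8 ketone in place of the exocyclic methylene) | O=C1CC[C@H]2[C@@H](C(C)C)C3=C(O[C@]2(C)CC[C@@H]2[C@@H]1CC2(C)C)C(C)(C)C(=O)C(C)(C)C3=O
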